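**Numbering used throughout.** Tetrahydrofuran: O1, C2 (4-oxygenated phenyl), C3 (benzofuranyl), C4 (3,5-dioxygenated phenyl), C5 (4-oxygenated phenyl). Dihydrobenzofuran: O1', C2', C3', benzo ring D = C3a'–C7a'. The two units are joined C3–C4'. Compounds are numbered 1–22 in the order of the steps.

## Analysis of the target

The target 22 is a resveratrol trimer in which a 2,3,4,5-tetraaryl tetrahydrofuran is joined through C3 to C4' of a 2,3-diaryl-2,3-dihydrobenzofuran. It carries eight free phenols: one on each of the aryl groups at C2, C5 and C2', two on each of the aryl groups at C4 and C3', and one at C6' of ring D. There are six stereocentres: C2'/C3' are trans (2'R,3'R), and in the tetrahydrofuran (2S,3S,4R,5S) the aryl groups on C2, C3 and C4 lie on one face and the C5 aryl on the other, so the C2/C3/C4 triad is all-cis and only C4/C5 is trans. The three ring C–O bonds at C2, C5 and C2' are benzylic and para to an oxygen-bearing ring; acids ionise them to quinone-methide-like cations that re-close to the more stable trans arrangement, which is welcome at C2', harmless at C5 and destructive at C2. The synthesis is hard for three reasons: the crowded cis triad is the contra-thermodynamic one, C4 and C5 must be set in the absolute sense next to a large aryl group that is itself chiral, and eight phenols must be unmasked without acid. The strategy rests on reading C2=C3 as an enol ether: O1–C2(aryl)=C3(ring D)–C4(aryl) is then the oxygen, carbonyl carbon, α-carbon and β-carbon of a 1,2,3-triarylpropenone, and the one missing ring atom, C5 with its aryl group, is a one-carbon unit that must bond to both O1 and C4.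

## Retrosynthetic reasoning

**22 ⇒ 21.** The last disconnection removes the hydrogens on C2 and C3 and the eight phenolic O–H bonds, leading back to the 2,3-dihydrofuran 21 with all phenols as benzyl ethers. The two C–H bonds are cut together because the target needs both hydrogens on the same face, that of the C5 aryl and opposite the C4 aryl. A syn addition from the surface of Pd/C delivers this pair in one event and leaves only the choice of face, which the allylic C4 aryl should decide. A proton-then-hydride reduction was not chosen as the main line: it passes through a cationic C2 centre in which C3 can equilibrate through the enol ether toward the 3,4-trans arrangement. Benzyl ethers are preferred to methyl ethers for a related reason: a Lewis-acidic dealkylation would ionise C2–O1 and turn the cis triad into trans, whereas benzyl groups fall under the neutral conditions of the hydrogenation itself, so reduction and deprotection become one step.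

**21 ⇒ 16 + 20.** Dihydrofuran 21 is cut at O1–C5 and C4–C5. This excises C5 as the benzylidene unit of diazoalkane 20 and leaves enone 16. These are the only two ring bonds whose cleavage leaves the other four ring atoms as a stable conjugated functional group. The cut also separates a fragment holding every other carbon from a small reagent, and both stereocentres of the C4/C5 pair arise in one step under the CuOTf–bisoxazoline catalyst. Forward, the carbene carbon of 20, bound to copper, must be taken up by the ketone oxygen of 16, and the resulting ylide must close onto C4 with C5 trans to C4. C4 is S in 21 and becomes 4R in 22 only through a change of substituent priorities. Because 20 is too labile to store, it is released in the flask from the sulfonylhydrazone salt 19.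

**16 ⇒ 14 + 15.** The C3=C4 double bond is cut into deoxybenzoin 14 and aldehyde 15, the aldol-type disconnection of an α-aryl chalcone. It gives the E isomer (aroyl trans to the β-aryl), whose s-cis conformer has only hydrogen pointing into the bay where C5 must arrive.

**14 ⇒ 12 + 13.** The CH2–C4' bond is cut to aryl bromide 12 and methyl ketone 13. Enolate arylation under Pd(OAc)2 and XPhos brings in the whole aryl ketone in one step. It also lets the handle on ring D be a bromine atom, which is inert in all earlier steps; an acetic acid side chain at C4' would interfere with the carbene chemistry that builds the dihydrobenzofuran.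

**12 ⇒ 11 ⇒ 10 ⇒ 9 ⇒ 8.** In 12 the C2'–C3' bond is cut. Going back through the cis isomer 11, this bond comes from insertion of the diaryl carbene of diazo compound 10 (from hydrazone 9 of ketone 8) into a C–H bond of the benzylic ether CH2. The chiral dirhodium carboxylate Rh2(R-PTAD)4 fixes C3'. Because C2' is epimerisable through its benzylic C–O bond, the kinetic cis product 11 is then converted into the stable trans isomer 12 without touching C3'. The only enantioselective step of the fragment thus sits early, on a simple compound, and every later stereocentre is set relative to it.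

**8 ⇒ 7 ⇒ 5 + 6; 5 ⇒ 3 + 4; 3 ⇒ 2 ⇒ 1.** Ketone 8 goes back through carbinol 7 to aldehyde 5 and Grignard reagent 6 (bond between the carbinol carbon and the 3,5-dioxygenated ring). Ether 5 is cut at O–CH2 into phenol 3 and chloride 4. Phenol 3 comes from 2 by removal of the one benzyl group that flanks the aldehyde, and 2 from bromide 1 by formylation. Ring D is therefore a single catalogue arene whose three substituents are differentiated by the formyl group: it enters next to bromine and then marks the neighbouring ether for cleavage. Bromide 1 is also the source of 6.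

**19 ⇒ 18 ⇒ 17.** Salt 19 is cut at C=N to aldehyde 17; condensation to sulfonylhydrazone 18 and deprotonation are one operation.

## Alternatives that were turned down

Alternative 1: ring D by alkyne cyclotrimerisation.
- Disconnection: ring D is cut at C3a'–C7a', C4'–C5' and C6'–C7'. This leads to the ynol-ether diyne A2, in which an ethynyl ether on the C2' oxygen is tethered through C3' to an alkyne on C3 of the finished tetrahydrofuran, and to ethoxyethyne A3.
- Forward step: Cp*RuCl(cod) joins the three alkynes, closing ring D and the fused dihydrofuran at once to give the heptamethyl 6'-ethyl ether of the target A1.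
- For it: the step is highly convergent and aromatisation is stereochemically silent, so no stereocentre is at risk in the key step.
- Against it: A2 must already contain the complete cis-triad tetrahydrofuran and both C2'/C3' centres in open-chain form, so the stereochemical problem is only moved into a longer precursor synthesis. The ethynyl ether of A2 sits on a benzylic carbon and is prone to sigmatropic rearrangement. Nothing in A2 decides whether the ethoxy group of A3 ends at C6' or C5'. A1 still needs eight alkyl ethers cleaved by a Lewis acid, which threatens C2.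
- Comparison: Alternative 1 is stronger in convergence and in the safety of its key step. The chosen route offers instead a key step that itself creates a ring and two stereocentres, a precursor (16) ten steps from catalogue compounds, and a neutral end game.

Alternative 2: aryl ketene [2+2], then ring expansion.
- Disconnection: C2–C3 and C4–C5 are cut, with O1 to be inserted later.
- Forward step: (4-methoxyphenyl)ketene A5, formed by photochemical Wolff rearrangement of the diazoketone A6, adds to the Z-diarylethene A7 to give the all-cis triarylcyclobutanone A4. Oxygen insertion next to the carbonyl group, introduction of the C5 aryl group and reduction would follow.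
- For it, and here it is stronger than the chosen route: the suprafacial addition to a Z-alkene, combined with the known preference of a ketene substituent to end up cis to the alkene substituents, writes the difficult all-cis C2/C3/C4 triad directly through a pericyclic preference. The chosen route must win it by face selection in a hydrogenation.
- Against it:
  - A5 dimerises readily and A7, a stilbene, is a poor ketenophile;
  - the light that converts A6 into A5 also isomerises or photocyclises A7;
  - the two alkene carbons of A7 are both aryl-substituted, so the regiochemistry (which carbon bonds to the ketene carbonyl) is not controlled;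
  - the only chiral element is the remote dihydrobenzofuran, so the absolute sense of three new centres is left to substrate bias;
  - the α-centres of A4 epimerise easily, and the oxygen insertion must distinguish two secondary benzylic α-carbons;
  - the C5 aryl is still missing, and its introduction at the carbonyl oxidation level followed by reduction is expected to place hydride anti to the C4 aryl and give 4,5-cis.
- Comparison: the chosen route offers catalyst control over C4/C5 and a single step after the key step instead of at least three.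

Alternative 3: late ortho-quinone methide [4+1].
- Disconnection: C2'–C3' and O1'–C2' are cut.
- Forward step: the ring D benzhydrol A9 is ionised to the ortho-quinone methide A10. The ylide made from the 4-methoxybenzyl sulfonium bromide A11 adds to the methide carbon and the phenoxide displaces the sulfide, closing the trans-dihydrofuran ring and giving the octamethyl ether of the target A8.
- For it, and here it is stronger than the chosen route: this annulation is a known reaction class, trans follows from anti addition and from thermodynamics, and the acid-labile dihydrobenzofuran is made last.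
- Against it: A9 presupposes the whole cis-triad tetrahydrofuran, whose synthesis this plan does not address. A10 is planar at C3', so C2' and C3' must be set in the absolute sense by a chiral analogue of A11 or by the tetrahydrofuran across the C3–C4' axis, with no reliable model. A8 again ends in an eightfold Lewis-acidic demethylation that the cis C2 centre is not expected to survive.
- Comparison: the chosen route inverts the order. The dihydrobenzofuran is made first by an established asymmetric method and then serves as the anchor; the uncertainty is concentrated in one copper-catalysed step and the route ends under neutral conditions.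

Key step: step 12

**Remarks on the chemistry**
- All eight phenols are carried as benzyl ethers, for the reason given in the first retrosynthetic paragraph; the precursor pair and the product of the key step are therefore 16, 20 and 21.
- Assumption: the enantiomer of the chiral rhodium catalyst written below is taken to give the configurations drawn. This is Rh2(R-PTAD)4, i.e. dirhodium tetrakis[(R)-(1-adamantyl)(phthalimido)acetate], in step 7. If the sense of induction is the opposite, the mirror-image catalyst is used and nothing else changes. Step 12 uses CuOTf with t-Bu-box, i.e. 2,2'-(propane-2,2-diyl)bis(4-tert-butyl-4,5-dihydro-1,3-oxazole); the ligand enantiomer that gives 21 is chosen by trial.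
- Compounds 1, 4, 13, 15 and 17 are taken as catalogue compounds.

## Route

Step 1
Reactants: 1 1,3-bis(benzyloxy)-5-bromobenzene
Product: 2 2,4-bis(benzyloxy)-6-bromobenzaldehyde
Conditions: POCl3, DMF, 0 → 80 °C; then aq NaOAc
Reagents that add atoms: N,N-dimethylformamide CN(C)C=O; water O
Why: Vilsmeier–Haack formylation; the chloroiminium ion should attack the position para to one benzyloxy group and ortho to the other (next to bromine) in preference to the position between the two benzyloxy groups, and the minor isomer is expected to be removable by crystallisation.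

Step 2
Reactants: 2 2,4-bis(benzyloxy)-6-bromobenzaldehyde
Product: 3 4-(benzyloxy)-2-bromo-6-hydroxybenzaldehyde
Conditions: MgBr2·OEt2, PhMe–Et2O, reflux; dilute aqueous work-up
Reagents that add atoms: none
Why: Chelation-controlled ether cleavage: magnesium held between the aldehyde oxygen and the ortho ether oxygen activates only that benzyl group for bromide attack at its CH2, so the para benzyl ether should survive.

Step 3
Reactants: 3 4-(benzyloxy)-2-bromo-6-hydroxybenzaldehyde; 4 1-(benzyloxy)-4-(chloromethyl)benzene
Product: 5 4-(benzyloxy)-2-{[4-(benzyloxy)phenyl]methoxy}-6-bromobenzaldehyde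
Conditions: K2CO3, NaI (cat.), DMF, 60 °C
Reagents that add atoms: none
Why: Williamson ether synthesis of a phenoxide with a reactive benzylic chloride; it installs the CH2 group that later becomes C2' with its aryl group.

Step 4
Reactants: 1 1,3-bis(benzyloxy)-5-bromobenzene; 5 4-(benzyloxy)-2-{[4-(benzyloxy)phenyl]methoxy}-6-bromobenzaldehyde
Product: 7 rac-[4-(benzyloxy)-2-{[4-(benzyloxy)phenyl]methoxy}-6-bromophenyl][3,5-bis(benzyloxy)phenyl]methanol, via [3,5-bis(benzyloxy)phenyl]magnesium bromide 6 (not isolated)
Conditions: 1, Mg, THF, 50 °C; then 5, THF, −20 °C → rt; aq NH4Cl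
Reagents that add atoms: none
Why: Grignard addition to an aldehyde; an arylmagnesium bromide does not exchange with the aryl bromide of 5 at this temperature, and the carbinol centre is racemic because it is oxidised in the next step.

Step 5
Reactants: 7 rac-[4-(benzyloxy)-2-{[4-(benzyloxy)phenyl]methoxy}-6-bromophenyl][3,5-bis(benzyloxy)phenyl]methanol
Product: 8 [4-(benzyloxy)-2-{[4-(benzyloxy)phenyl]methoxy}-6-bromophenyl][3,5-bis(benzyloxy)phenyl]methanone
Conditions: Dess–Martin periodinane, CH2Cl2, rt
Reagents that add atoms: none
Why: Dess–Martin oxidation of a hindered diaryl carbinol; the reagent tolerates benzyl ethers and the aryl bromide.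

Step 6
Reactants: 8 [4-(benzyloxy)-2-{[4-(benzyloxy)phenyl]methoxy}-6-bromophenyl][3,5-bis(benzyloxy)phenyl]methanone
Product: 9 {[4-(benzyloxy)-2-{[4-(benzyloxy)phenyl]methoxy}-6-bromophenyl][3,5-bis(benzyloxy)phenyl]methylidene}hydrazine (E/Z mixture)
Conditions: N2H4·H2O (excess), AcOH (cat.), n-BuOH, 110 °C, sealed vessel
Reagents that add atoms: hydrazine NN
Why: Condensation of a diaryl ketone with hydrazine to the N-unsubstituted hydrazone; forcing conditions are chosen because the carbonyl group is flanked by two ortho substituents, and the electron-rich aryl bromide is not displaced without a metal catalyst.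

Step 7
Reactants: 9 {[4-(benzyloxy)-2-{[4-(benzyloxy)phenyl]methoxy}-6-bromophenyl][3,5-bis(benzyloxy)phenyl]methylidene}hydrazine (E/Z mixture)
Product: 11 (2S,3R)-6-(benzyloxy)-2-[4-(benzyloxy)phenyl]-3-[3,5-bis(benzyloxy)phenyl]-4-bromo-2,3-dihydro-1-benzofuran (cis), via diaryldiazomethane 10 (not isolated)
Conditions: MnO2, CH2Cl2, 0 °C, filter; then Rh2(R-PTAD)4 (1 mol%), CH2Cl2, −20 °C → rt
Reagents that add atoms: none
Why: Dehydrogenation of the hydrazone to the diaryldiazomethane, then dirhodium-catalysed intramolecular 1,5 C–H insertion of the donor/donor carbene into the ether CH2, which is activated by oxygen and by the 4-benzyloxyphenyl ring. The concerted three-centre insertion places the two aryl groups cis, and the chiral carboxylate ligands select the face of the carbene, which fixes C3' as R (C2' is S at this stage).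

Step 8
Reactants: 11 (2S,3R)-6-(benzyloxy)-2-[4-(benzyloxy)phenyl]-3-[3,5-bis(benzyloxy)phenyl]-4-bromo-2,3-dihydro-1-benzofuran (cis)
Product: 12 (2R,3R)-6-(benzyloxy)-2-[4-(benzyloxy)phenyl]-3-[3,5-bis(benzyloxy)phenyl]-4-bromo-2,3-dihydro-1-benzofuran (trans)
Conditions: BF3·OEt2 (0.3 equiv), CH2Cl2, −20 → 0 °C
Reagents that add atoms: none
Why: Lewis-acid-mediated epimerisation: reversible heterolysis of the C2'–O1' bond to the 4-benzyloxybenzyl cation and re-closure should give the thermodynamically preferred trans isomer, with C2' going from S to R while C3' is not involved.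

Step 9
Reactants: 12 (2R,3R)-6-(benzyloxy)-2-[4-(benzyloxy)phenyl]-3-[3,5-bis(benzyloxy)phenyl]-4-bromo-2,3-dihydro-1-benzofuran (trans); 13 1-[4-(benzyloxy)phenyl]ethan-1-one
Product: 14 1-[4-(benzyloxy)phenyl]-2-{(2R,3R)-6-(benzyloxy)-2-[4-(benzyloxy)phenyl]-3-[3,5-bis(benzyloxy)phenyl]-2,3-dihydro-1-benzofuran-4-yl}ethan-1-one
Conditions: Pd(OAc)2 (3 mol%), XPhos (6 mol%), K3PO4, 13 (2 equiv), PhMe, 100 °C
Reagents that add atoms: none
Why: Buchwald–Hartwig-type palladium-catalysed α-arylation of a methyl ketone enolate; the ortho-substituted bromide and the excess of ketone favour monoarylation, and the mild phosphate base leaves the dihydrobenzofuran untouched.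

Step 10
Reactants: 14 1-[4-(benzyloxy)phenyl]-2-{(2R,3R)-6-(benzyloxy)-2-[4-(benzyloxy)phenyl]-3-[3,5-bis(benzyloxy)phenyl]-2,3-dihydro-1-benzofuran-4-yl}ethan-1-one; 15 3,5-bis(benzyloxy)benzaldehyde
Product: 16 (2E)-1-[4-(benzyloxy)phenyl]-2-{(2R,3R)-6-(benzyloxy)-2-[4-(benzyloxy)phenyl]-3-[3,5-bis(benzyloxy)phenyl]-2,3-dihydro-1-benzofuran-4-yl}-3-[3,5-bis(benzyloxy)phenyl]prop-2-en-1-one
Conditions: piperidine, AcOH (cat.), PhMe, reflux, Dean–Stark
Reagents that add atoms: none
Why: Knoevenagel-type condensation of a deoxybenzoin with an aryl aldehyde; reversible addition and elimination should lead to the E isomer, in which the aroyl group is trans to the new β-aryl group.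

Step 11
Reactants: 17 4-(benzyloxy)benzaldehyde
Product: 19 sodium salt of N'-[(E)-4-(benzyloxy)benzylidene]-4-methylbenzenesulfonohydrazide, via neutral N-tosylhydrazone 18 (not isolated)
Conditions: TsNHNH2, MeOH, rt; then NaOMe (1.0 equiv), MeOH, rt, evaporate and dry in vacuo
Reagents that add atoms: 4-methylbenzenesulfonohydrazide Cc1ccc(cc1)S(=O)(=O)NN; sodium methoxide [Na+].[O-]C
Why: Condensation to the tosylhydrazone and deprotonation give the storable Bamford–Stevens precursor of the aryl diazomethane.

Step 12
Reactants: 16 (2E)-1-[4-(benzyloxy)phenyl]-2-{(2R,3R)-6-(benzyloxy)-2-[4-(benzyloxy)phenyl]-3-[3,5-bis(benzyloxy)phenyl]-2,3-dihydro-1-benzofuran-4-yl}-3-[3,5-bis(benzyloxy)phenyl]prop-2-en-1-one; 19 sodium salt of N'-[(E)-4-(benzyloxy)benzylidene]-4-methylbenzenesulfonohydrazide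
Product: 21 (2S,3S)-2,5-bis[4-(benzyloxy)phenyl]-4-{(2R,3R)-6-(benzyloxy)-2-[4-(benzyloxy)phenyl]-3-[3,5-bis(benzyloxy)phenyl]-2,3-dihydro-1-benzofuran-4-yl}-3-[3,5-bis(benzyloxy)phenyl]-2,3-dihydrofuran, via 1-(benzyloxy)-4-(diazomethyl)benzene 20 (not isolated)
Conditions: (CuOTf)2·C6H6 (5 mol%), t-Bu-box (11 mol%, the enantiomer that gives the configuration drawn), 15-crown-5 (10 mol%), 19 added in portions, 1,4-dioxane, 40 °C; chromatography on Et3N-deactivated silica
Reagents that add atoms: none
Why: Proposed new method: thermolysis of salt 19 (Bamford–Stevens) feeds diazoalkane 20 slowly to the CuOTf–bisoxazoline complex (monovalent copper), which loses N2 to give an electrophilic copper-bound benzylidene; the carbonyl oxygen of 16, made nucleophilic by the 4-benzyloxyphenyl group, adds to it, and the copper-associated vinyl carbonyl ylide, in the s-cis conformation of the O=C2–C3=C4 unit, closes between C5 and C4 (furan positions 2 and 3 of 21 are C5 and C4 of the target numbering). The closest known reaction types are the copper-catalysed asymmetric [4+1] reaction of enones with diazoacetates and the Cloke–Wilson rearrangement of aryl cyclopropyl ketones, to which any cyclopropanation of C3=C4 would converge; a donor-only aryl carbene and a 1,2,3-triarylpropenone have not been used in this way. The one ring formed, the dihydrofuran, is closed by a six-electron 1,5-closure of the 2-oxapentadienyl system, formally 5-endo-trig, with O1–C5 formed first and C4–C5 second. C4 is set by the face of the β-carbon that the copper-bound carbon attacks, which is the task of the twofold-symmetric bisoxazoline working with or against the bias of the neighbouring (2R,3R)-dihydrobenzofuran, whose C3' aryl flanks the C3–C4' axis; because that unit is already enantiopure the two outcomes are diastereomers and can be separated. C5 is set relative to C4: a free ylide closing in a concerted disrotatory way would need its aryl group turned inward to give trans, so the trans result is expected from stepwise closure of the copper-bound ylide through the transition state with the two aryl groups anti, and, failing that, from equilibration, since the benzylic C5–O1 bond of the enol ether ionises reversibly to a zwitterion and re-closes trans without touching C4. The selectivities needed are attack at oxygen over attack at C3=C4, which the electron-poor, trisubstituted and hindered alkene should secure, and carbene–enone coupling over carbene dimerisation, which the slow release of 20 in the flask should secure.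

Step 13
Reactants: 21 (2S,3S)-2,5-bis[4-(benzyloxy)phenyl]-4-{(2R,3R)-6-(benzyloxy)-2-[4-(benzyloxy)phenyl]-3-[3,5-bis(benzyloxy)phenyl]-2,3-dihydro-1-benzofuran-4-yl}-3-[3,5-bis(benzyloxy)phenyl]-2,3-dihydrofuran
Product: 22 5-{(2R,3R)-4-[(2S,3S,4R,5S)-4-(3,5-dihydroxyphenyl)-2,5-bis(4-hydroxyphenyl)oxolan-3-yl]-6-hydroxy-2-(4-hydroxyphenyl)-2,3-dihydro-1-benzofuran-3-yl}benzene-1,3-diol
Conditions: H2 (30 bar), 10% Pd/C, THF–MeOH (1:1), 25 → 40 °C
Reagents that add atoms: none
Why: Heterogeneous catalytic hydrogenation with concurrent hydrogenolysis of the eight benzyl ethers. Syn delivery of both hydrogens to the face of C2=C3 opposite the allylic C4 aryl group (the face of the C5 aryl) sets C2 (S) and C3 (S) together and gives the 2,3-cis, 3,4-cis, 4,5-trans array. The neutral medium leaves the benzylic C–O bonds at C2, C5 and C2' un-ionised, so no centre is epimerised.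

## Compound list

1 | 1,3-bis(benzyloxy)-5-bromobenzene | Brc1cc(OCc2ccccc2)cc(OCc2ccccc2)c1 | starting material
2 | 2,4-bis(benzyloxy)-6-bromobenzaldehyde | O=Cc1c(Br)cc(OCc2ccccc2)cc1OCc1ccccc1 | intermediate
3 | 4-(benzyloxy)-2-bromo-6-hydroxybenzaldehyde | O=Cc1c(Br)cc(OCc2ccccc2)cc1O | intermediate
4 | 1-(benzyloxy)-4-(chloromethyl)benzene | ClCc1ccc(OCc2ccccc2)cc1 | starting material
5 | 4-(benzyloxy)-2-{[4-(benzyloxy)phenyl]methoxy}-6-bromobenzaldehyde | O=Cc1c(Br)cc(OCc2ccccc2)cc1OCc1ccc(OCc2ccccc2)cc1 | intermediate
6 | [3,5-bis(benzyloxy)phenyl]magnesium bromide (not isolated) | Br[Mg]c1cc(OCc2ccccc2)cc(OCc2ccccc2)c1 | intermediate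
7 | rac-[4-(benzyloxy)-2-{[4-(benzyloxy)phenyl]methoxy}-6-bromophenyl][3,5-bis(benzyloxy)phenyl]methanol | OC(c1cc(OCc2ccccc2)cc(OCc2ccccc2)c1)c1c(Br)cc(OCc2ccccc2)cc1OCc1ccc(OCc2ccccc2)cc1 | intermediate
8 | [4-(benzyloxy)-2-{[4-(benzyloxy)phenyl]methoxy}-6-bromophenyl][3,5-bis(benzyloxy)phenyl]methanone | O=C(c1cc(OCc2ccccc2)cc(OCc2ccccc2)c1)c1c(Br)cc(OCc2ccccc2)cc1OCc1ccc(OCc2ccccc2)cc1 | intermediate
9 | {[4-(benzyloxy)-2-{[4-(benzyloxy)phenyl]methoxy}-6-bromophenyl][3,5-bis(benzyloxy)phenyl]methylidene}hydrazine (E/Z mixture) | NN=C(c1cc(OCc2ccccc2)cc(OCc2ccccc2)c1)c1c(Br)cc(OCc2ccccc2)cc1OCc1ccc(OCc2ccccc2)cc1 | intermediate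
10 | 5-(benzyloxy)-1-{[4-(benzyloxy)phenyl]methoxy}-3-bromo-2-{[3,5-bis(benzyloxy)phenyl](diazo)methyl}benzene (not isolated) | [N-]=[N+]=C(c1cc(OCc2ccccc2)cc(OCc2ccccc2)c1)c1c(Br)cc(OCc2ccccc2)cc1OCc1ccc(OCc2ccccc2)cc1 | intermediate
11 | (2S,3R)-6-(benzyloxy)-2-[4-(benzyloxy)phenyl]-3-[3,5-bis(benzyloxy)phenyl]-4-bromo-2,3-dihydro-1-benzofuran (cis) | Brc1cc(OCc2ccccc2)cc2c1[C@@H](c1cc(OCc3ccccc3)cc(OCc3ccccc3)c1)[C@@H](c1ccc(OCc3ccccc3)cc1)O2 | intermediate
12 | (2R,3R)-6-(benzyloxy)-2-[4-(benzyloxy)phenyl]-3-[3,5-bis(benzyloxy)phenyl]-4-bromo-2,3-dihydro-1-benzofuran (trans) | Brc1cc(OCc2ccccc2)cc2c1[C@@H](c1cc(OCc3ccccc3)cc(OCc3ccccc3)c1)[C@H](c1ccc(OCc3ccccc3)cc1)O2 | intermediate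
13 | 1-[4-(benzyloxy)phenyl]ethan-1-one | CC(=O)c1ccc(OCc2ccccc2)cc1 | starting material
14 | 1-[4-(benzyloxy)phenyl]-2-{(2R,3R)-6-(benzyloxy)-2-[4-(benzyloxy)phenyl]-3-[3,5-bis(benzyloxy)phenyl]-2,3-dihydro-1-benzofuran-4-yl}ethan-1-one | O=C(Cc1cc(OCc2ccccc2)cc2c1[C@@H](c1cc(OCc3ccccc3)cc(OCc3ccccc3)c1)[C@H](c1ccc(OCc3ccccc3)cc1)O2)c1ccc(OCc2ccccc2)cc1 | intermediate
15 | 3,5-bis(benzyloxy)benzaldehyde | O=Cc1cc(OCc2ccccc2)cc(OCc2ccccc2)c1 | starting material
16 | (2E)-1-[4-(benzyloxy)phenyl]-2-{(2R,3R)-6-(benzyloxy)-2-[4-(benzyloxy)phenyl]-3-[3,5-bis(benzyloxy)phenyl]-2,3-dihydro-1-benzofuran-4-yl}-3-[3,5-bis(benzyloxy)phenyl]prop-2-en-1-one (precursor of the key step) | O(Cc4ccccc4)c1ccc(C(=O)/C(=C/c2cc(OCc4ccccc4)cc(OCc4ccccc4)c2)c2cc(OCc4ccccc4)cc3c2[C@@H](c2cc(OCc4ccccc4)cc(OCc4ccccc4)c2)[C@H](c2ccc(OCc4ccccc4)cc2)O3)cc1 | intermediate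
17 | 4-(benzyloxy)benzaldehyde | O=Cc1ccc(OCc2ccccc2)cc1 | starting material
18 | N'-[(E)-4-(benzyloxy)benzylidene]-4-methylbenzenesulfonohydrazide (not isolated) | Cc1ccc(cc1)S(=O)(=O)N/N=C/c1ccc(OCc2ccccc2)cc1 | intermediate
19 | sodium salt of N'-[(E)-4-(benzyloxy)benzylidene]-4-methylbenzenesulfonohydrazide | [Na+].Cc1ccc(cc1)S(=O)(=O)[N-]/N=C/c1ccc(OCc2ccccc2)cc1 | intermediate
20 | 1-(benzyloxy)-4-(diazomethyl)benzene (not isolated; precursor of the key step) | [N-]=[N+]=Cc1ccc(OCc2ccccc2)cc1 | intermediate
21 | (2S,3S)-2,5-bis[4-(benzyloxy)phenyl]-4-{(2R,3R)-6-(benzyloxy)-2-[4-(benzyloxy)phenyl]-3-[3,5-bis(benzyloxy)phenyl]-2,3-dihydro-1-benzofuran-4-yl}-3-[3,5-bis(benzyloxy)phenyl]-2,3-dihydrofuran (4,5-trans in target numbering; product of the key step) | O(Cc5ccccc5)c1ccc(C2=C(c3cc(OCc5ccccc5)cc4c3[C@@H](c3cc(OCc5ccccc5)cc(OCc5ccccc5)c3)[C@H](c3ccc(OCc5ccccc5)cc3)O4)[C@H](c3cc(OCc5ccccc5)cc(OCc5ccccc5)c3)[C@@H](c3ccc(OCc5ccccc5)cc3)O2)cc1 | intermediate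
22 | 5-{(2R,3R)-4-[(2S,3S,4R,5S)-4-(3,5-dihydroxyphenyl)-2,5-bis(4-hydroxyphenyl)oxolan-3-yl]-6-hydroxy-2-(4-hydroxyphenyl)-2,3-dihydro-1-benzofuran-3-yl}benzene-1,3-diol | Oc1ccc([C@H]2O[C@H](c3ccc(O)cc3)[C@@H](c3cc(O)cc(O)c3)[C@H]2c2cc(O)cc3c2[C@@H](c2cc(O)cc(O)c2)[C@H](c2ccc(O)cc2)O3)cc1 | target

## Step count and least certain steps

Total: 13 steps. Longest linear sequence: 12 steps (steps 1–10, 12, 13); step 11 is a one-step side branch.

**Step 12 (key step, proposed new method).**
- Most likely failure: the copper-bound benzylidene is consumed by a second molecule of diazoalkane (carbene dimerisation, azine formation) faster than the hindered ketone oxygen captures it.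
- Further concerns: three-membered closure of the ylide onto the carbonyl carbon instead of 1,5-closure, insufficient ligand control at C4 against the bias of the dihydrobenzofuran, and incomplete trans selection at C5.
- Fallback in known chemistry, from 16 back to 21: chloride 4 is quaternised with tetrahydrothiophene to 1-{[4-(benzyloxy)phenyl]methyl}thiolan-1-ium chloride F1. Its ylide (KOt-Bu, THF–MeCN, −40 °C → rt) adds to C4 of 16 and the enolate closes at C3 (Corey–Chaykovsky cyclopropanation by Michael-initiated ring closure), giving the aroyl triaryl cyclopropane F2. Sc(OTf)3 (cat.) in CH2Cl2 then effects the Cloke–Wilson ring expansion through the benzylic zwitterion at C5, which closes at oxygen to the trans-dihydrofuran 21. C4 is set under substrate control and the diastereomers are separated; a chiral sulfide in place of tetrahydrothiophene is the asymmetric variant.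

**Step 13.**
- Most likely failure: hydrogenolysis of the benzylic C5–O1 bond while it is still an enol-ether bond (and of C2'–O1'), competing with the slow saturation of the hindered tetrasubstituted alkene.
- Further concern: delivery of hydrogen from the face of the C4 aryl.
- Fallback, from 21 back to 22: the reduction is separated from the deprotection and changed to an ionic hydrogenation (Et3SiH in excess, CF3CO2H, CH2Cl2, −78 → −40 °C). Protonation of C3 on the face away from the C4 aryl and hydride delivery to C2 on the face away from the C3 aryl should give the octabenzyl ether of the target F3; the low temperature and the excess of silane are meant to trap the cation before C3 equilibrates. Diastereomers can be separated at this lipophilic stage. Mild hydrogenolysis (H2, 1 bar, Pd/C, EtOAc–MeOH) then gives 22.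

**Step 6.**
- Most likely failure: no condensation, because both faces of the carbonyl group are shielded by the two ortho substituents of ring D, so the carbene precursor is not reached.
- Fallback, from 8 back to 12 (it also bypasses steps 7 and 8): a phosphazene base (t-Bu-P4) deprotonates the ether CH2 and the carbanion adds to the ketone, giving the tertiary alcohol 6-(benzyloxy)-2-[4-(benzyloxy)phenyl]-3-[3,5-bis(benzyloxy)phenyl]-4-bromo-2,3-dihydro-1-benzofuran-3-ol F4. Acid-catalysed dehydration (TsOH, PhMe) gives 6-(benzyloxy)-2-[4-(benzyloxy)phenyl]-3-[3,5-bis(benzyloxy)phenyl]-4-bromo-1-benzofuran F5. Ionic hydrogenation (Et3SiH, CF3CO2H) gives the racemic trans-dihydrobenzofuran, that is 12 together with its enantiomer (2S,3S)-6-(benzyloxy)-2-[4-(benzyloxy)phenyl]-3-[3,5-bis(benzyloxy)phenyl]-4-bromo-2,3-dihydro-1-benzofuran F6. Chromatography on a chiral stationary phase delivers 12.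

**Step 9.**
- Most likely failure: slow coupling at the ortho-encumbered bromide, with competing reductive debromination or double arylation of the ketone.
- Fallback, from 12 back to 14: copper-free Sonogashira coupling (Pd(MeCN)2Cl2, XPhos, Cs2CO3, MeCN) with 1-(benzyloxy)-4-ethynylbenzene gives (2R,3R)-6-(benzyloxy)-2-[4-(benzyloxy)phenyl]-4-{[4-(benzyloxy)phenyl]ethynyl}-3-[3,5-bis(benzyloxy)phenyl]-2,3-dihydro-1-benzofuran F7. Gold-catalysed hydration (Ph3PAuNTf2, monovalent gold, aqueous dioxane) places the carbonyl group on the alkyne carbon next to the electron-rich 4-benzyloxyphenyl ring and gives 14.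

## Further compounds

F1 | step 12 | 1-{[4-(benzyloxy)phenyl]methyl}thiolan-1-ium chloride | [Cl-].C(c1ccccc1)Oc1ccc(C[S+]2CCCC2)cc1
F2 | step 12 | [4-(benzyloxy)phenyl]{1-[(2R,3R)-6-(benzyloxy)-2-[4-(benzyloxy)phenyl]-3-[3,5-bis(benzyloxy)phenyl]-2,3-dihydro-1-benzofuran-4-yl]-2-[3,5-bis(benzyloxy)phenyl]-3-[4-(benzyloxy)phenyl]cyclopropyl}methanone (aryl groups on C2 and C3 trans; aroyl trans to the C2 aryl; C2 configured as C4 of 21) | O=C(c1ccc(OCc2ccccc2)cc1)[C@@]1(c2cc(OCc3ccccc3)cc3c2[C@@H](c2cc(OCc4ccccc4)cc(OCc4ccccc4)c2)[C@H](c2ccc(OCc4ccccc4)cc2)O3)[C@H](c2cc(OCc3ccccc3)cc(OCc3ccccc3)c2)[C@H]1c1ccc(OCc2ccccc2)cc1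
F3 | step 13 | octabenzyl ether of 22 | O(Cc4ccccc4)c1ccc([C@H]2O[C@H](c3ccc(OCc4ccccc4)cc3)[C@@H](c3cc(OCc4ccccc4)cc(OCc4ccccc4)c3)[C@H]2c2cc(OCc4ccccc4)cc3c2[C@@H](c2cc(OCc4ccccc4)cc(OCc4ccccc4)c2)[C@H](c2ccc(OCc4ccccc4)cc2)O3)cc1
F4 | step 6 | 6-(benzyloxy)-2-[4-(benzyloxy)phenyl]-3-[3,5-bis(benzyloxy)phenyl]-4-bromo-2,3-dihydro-1-benzofuran-3-ol (racemic mixture of diastereomers) | Brc1cc(OCc2ccccc2)cc2OC(c3ccc(OCc4ccccc4)cc3)C(O)(c3cc(OCc4ccccc4)cc(OCc4ccccc4)c3)c12
F5 | step 6 | 6-(benzyloxy)-2-[4-(benzyloxy)phenyl]-3-[3,5-bis(benzyloxy)phenyl]-4-bromo-1-benzofuran | Brc1cc(OCc2ccccc2)cc2oc(-c3ccc(OCc4ccccc4)cc3)c(-c3cc(OCc4ccccc4)cc(OCc4ccccc4)c3)c12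
F6 | step 6 | (2S,3S)-6-(benzyloxy)-2-[4-(benzyloxy)phenyl]-3-[3,5-bis(benzyloxy)phenyl]-4-bromo-2,3-dihydro-1-benzofuran (enantiomer of 12) | Brc1cc(OCc2ccccc2)cc2c1[C@H](c1cc(OCc3ccccc3)cc(OCc3ccccc3)c1)[C@@H](c1ccc(OCc3ccccc3)cc1)O2
F7 | step 9 | (2R,3R)-6-(benzyloxy)-2-[4-(benzyloxy)phenyl]-4-{[4-(benzyloxy)phenyl]ethynyl}-3-[3,5-bis(benzyloxy)phenyl]-2,3-dihydro-1-benzofuran | C(#Cc1cc(OCc2ccccc2)cc2c1[C@@H](c1cc(OCc3ccccc3)cc(OCc3ccccc3)c1)[C@H](c1ccc(OCc3ccccc3)cc1)O2)c1ccc(OCc2ccccc2)cc1
A1 | alternative 1 | heptamethyl 6'-ethyl ether of the target | COc1ccc([C@H]2O[C@H](c3ccc(OC)cc3)[C@@H](c3cc(OC)cc(OC)c3)[C@H]2c2cc(OCC)cc3c2[C@@H](c2cc(OC)cc(OC)c2)[C@H](c2ccc(OC)cc2)O3)cc1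
A2 | alternative 1 | ynol-ether diyne: tetrahydrofuran of A1 carrying at C3 the chain C≡C–CH(3,5-dimethoxyphenyl)–CH(4-methoxyphenyl)–O–C≡CH, configured as in A1 | COc1ccc([C@H]2O[C@H](c3ccc(OC)cc3)[C@@H](c3cc(OC)cc(OC)c3)[C@H]2C#C[C@@H](c2cc(OC)cc(OC)c2)[C@H](c2ccc(OC)cc2)OC#C)cc1
A3 | alternative 1 | ethoxyethyne | CCOC#C
A4 | alternative 2 | all-cis 2,3,4-triarylcyclobutanone | COc1ccc([C@H]2C(=O)[C@@H](c3cc(OC)cc(OC)c3)[C@H]2c2cc(OC)cc3c2[C@@H](c2cc(OC)cc(OC)c2)[C@H](c2ccc(OC)cc2)O3)cc1
A5 | alternative 2 | (4-methoxyphenyl)ketene | COc1ccc(C=C=O)cc1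
A6 | alternative 2 | 2-diazo-1-(4-methoxyphenyl)ethan-1-one | COc1ccc(C(=O)C=[N+]=[N-])cc1
A7 | alternative 2 | (2R,3R)-4-[(Z)-2-(3,5-dimethoxyphenyl)ethenyl]-3-(3,5-dimethoxyphenyl)-6-methoxy-2-(4-methoxyphenyl)-2,3-dihydro-1-benzofuran | COc1cc(OC)cc(/C=C\c2cc(OC)cc3c2[C@@H](c2cc(OC)cc(OC)c2)[C@H](c2ccc(OC)cc2)O3)c1
A8 | alternative 3 | octamethyl ether of the target | COc1ccc([C@H]2O[C@H](c3ccc(OC)cc3)[C@@H](c3cc(OC)cc(OC)c3)[C@H]2c2cc(OC)cc3c2[C@@H](c2cc(OC)cc(OC)c2)[C@H](c2ccc(OC)cc2)O3)cc1
A9 | alternative 3 | ring D benzhydrol: heptamethyl tetrahydrofuran carrying at C3 a 2-[(3,5-dimethoxyphenyl)(hydroxy)methyl]-3-hydroxy-5-methoxyphenyl group (carbinol centre unspecified) | COc1ccc([C@H]2O[C@H](c3ccc(OC)cc3)[C@@H](c3cc(OC)cc(OC)c3)[C@H]2c2cc(OC)cc(O)c2C(O)c2cc(OC)cc(OC)c2)cc1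
A10 | alternative 3 | ortho-quinone methide derived from A9 | COc1ccc([C@H]2O[C@H](c3ccc(OC)cc3)[C@@H](c3cc(OC)cc(OC)c3)[C@H]2C2=CC(OC)=CC(=O)C2=Cc2cc(OC)cc(OC)c2)cc1
A11 | alternative 3 | 1-[(4-methoxyphenyl)methyl]thiolan-1-ium bromide | COc1ccc(C[S+]2CCCC2)cc1.[Br-]
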